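## The problem

Epoxytwinol A (25) is a C2-symmetric pentacycle made of two 5,6,7,8-tetrahydro-1H-isochromene halves. Each half is numbered as an isochromene (C1 ether methine, O2, C3 methyl carbinol carbon, C4 methine, C4a, C5 ketone, C6 and C7 oxirane carbons, C8 carbinol, C8a), with primes for the second half. Ring A (C4a, C5, C6, C7, C8, C8a) is an epoxycyclohexenone and ring B (C1, O2, C3, C4, C4a, C8a) a dihydropyran. The bonds C1–C1' and C4–C4' close the central cycloocta-1,5-diene ring C (C1, C8a, C4a, C4, C4', C4a', C8a', C1'). There are twelve stereocentres, six per half (1S,3R,4S,6R,7R,8S). Only C3 and C4 need absolute control: C1 follows from them, because each pyran oxygen can bridge ring C only on the face that carries its own C3. C6, C7 and C8 lie on the periphery, where the shape of the finished cage is the only control element (oxirane on the face of O2, hydroxyl anti to it). The epoxy ketone, the allylic carbinol and the enone will not survive strong base, Lewis acids or reducing metals, so they must appear last. The enabling feature is ring A itself: it carries oxygen at C5 and C8, para to each other and flanking the tetrasubstituted C4a=C8a bond. At the arene oxidation level C4a and C8a therefore map onto the two carbons of an alkyne, C5–C8 with both oxygens onto a 2-oxygenated furan, and C1 onto the formyl carbon of an ynal.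

## Retrosynthesis

**Rings A and A' back to arenes (25 to 21).** The four oxirane C–O bonds, the two C8–H bonds and the two C5 carbonyls are removed in turn, through diol bis-ketal 24, bis(epoxy ketone) 23 and bis(quinone monoketal) 22, to the bis(4-methoxyphenol) cage 21. Carrying an epoxy quinol through the cage assembly is not an option, since none of the cage-forming reagents tolerates it. Cage 21 has only two phenols, aryl and bridgehead ethers and six stereocentres. This cut fixes the oxygen pattern: C8 must be the free phenol (it becomes the ketone that is reduced) and C5 the methyl ether (it becomes the ketal unmasked last). The forward steps must pick the C6=C7 alkene over C4a=C8a and choose the convex face twice.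

**The cage (21 to 16).** The two C1–O2 ether bonds and the C1–C1' bond are cut, through silyl ether 20, alkene diol 18 and its silyl ether 17, to dialdehyde 16. Carbonyl olefination closes ring C first; anti-dioxygenation of the new alkene by the two carbinol oxygens follows (bromoetherification, then silver-assisted closure). Two shorter orders were weighed and set aside:
- Pinacol coupling followed by acid-mediated double etherification puts a benzylic cation next to a carbinol and invites a hydride shift; it is kept as a fallback.
- Reductive union of the two C1 carbons after closing both pyrans as cyclic acetals has no precedent on this substrate class.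

The chosen order is stereoconvergent: C1 and C1' need no external control. The precursor 16 is two arenes on an acyclic hexane. The forward reactions must close an eight-membered ring and make the alkene react faster than two electron-rich arenes.

**Oxygen exchange (16 to 13).** O–Si and O–CH3 bonds only: 16 from phenol 15, 15 from tetramethyl ether 14, 14 from phenol 13. The cycloaddition delivers OH at C5 and OMe at C8, the reverse of what the endgame needs. It also places the aldehyde next to the C8 methoxy group, so chelation-controlled cleavage with BCl3 swaps the two after exhaustive methylation.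

**Both arenes (13 to 10 and 11).** Four C–C bonds are cut (C4a–C5 and C8–C8a in each half), giving bis-ynal 10 and two molecules of 2-methoxyfuran (11). Against a cross-coupling of preformed arenes onto C4/C4', this builds each arene on a stereocentre that is never touched. It also places the formyl carbon that becomes C1 and differentiates the C5 and C8 oxygens. Two rings and all substituents of 13 are traded for a C2-symmetric diyne and a commercial furan. The forward reaction needs regioselectivity and must choose C≡C over C=O.

**The C2-symmetric bis-ynal (10 to 1).** The two C–CHO bonds are cut first, giving diyne 8 (formylation of the acetylide with DMF). Diyne 8 comes from dialdehyde 6 and diazophosphonate 7. Dialdehyde 6 comes from diol 5, silylated diester 4 and diol diester 3 by redox and protection. The central C4–C4' bond of 3 is cut last: oxidative dimerisation of the alkoxide enolate 2 of methyl (R)-3-hydroxybutanoate (1). This takes both carbinol centres from the chiral pool and sets both methines in the anti sense of the Fráter–Seebach alkylation, the relation required between C3 and C4.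

## Roads not taken

**Alternative 1:** double [2+2+2] on a dioxocane. The cut removes both arenes from a tetraboryl aromatic cage A1. Its precursor is the 5,8-dimethyl-2,3,6,7-tetrakis(borylethynyl)-1,4-dioxocane A2; CpCo(CO)2 would combine each transannular diyne pair with acetylene A3, forming six C–C bonds.
- Merits: it is highly convergent, all six sp3 centres of the core precede the arenes, and the cage and both arenes arise in one step.
- Weak points: A2 is the real problem. It is an eight-membered bis-ether with six stereocentres and vicinal propargylic ether carbons, with no evident stereocontrolled access. The metallacycle has to span ring C while cage strain builds up, in competition with pairing of the vicinal alkynes. Oxidation of the four C–B bonds of A1 gives two hydroquinones in which C5 and C8 are no longer differentiated, so the ketone/carbinol distinction has no handle.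
- Comparison: with A2 in hand this road would be shorter and would avoid the olefination and bromoetherification sequence. The chosen plan sets against it an acyclic precursor whose stereocentres come from a chiral-pool dimerisation, and arene oxygens that are differentiated from the moment they are made.

**Alternative 2:** cage-directed double epoxidation. The cut is the four oxirane C–O bonds; Weitz–Scheffer epoxidation of compound 22 gives the bis(epoxy ketone) bis-ketal A4, which is compound 23.
- Merits: the fragile oxiranes come at the very end, the cage is the control element, and the peroxide finds the disubstituted C6=C7 bond, not C4a=C8a.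
- Weak points: as a strategy-defining step it makes no skeletal bond and leaves the assembly of 22 open; its face selectivity is a prediction from shape.
- Comparison: this road is contained in the chosen plan (step 16), so at that step the two carry the same risk. The chosen plan adds the answer to where 22 comes from.

**Alternative 3:** glyoxal double oxa-Pictet–Spengler. The cut is C1–O2 and C1–C8a in both halves; under acid the diaryl diol A6 and glyoxal A7 would give the bis(4-methoxyphenol) cage A5, which is compound 21.
- Merits: four bonds and three rings form in one redox-neutral step without protecting groups. Only C8a, ortho to the free phenol, can close a six-membered ring. It would reach 21 about seven steps sooner than the chosen route, which is a real advantage.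
- Weak points: A6 needs both aryl groups on the vicinal stereocentres C4/C4', and no stereocontrolled way to make these benzylic centres is apparent. After the first cyclisation the second oxocarbenium ion is flanked by an alkoxy-bearing carbon, which destabilises it inductively, and it must close ring C in the same event. A7 and a 1,4-diol can rest as cyclic hemiacetals or oligomers.
- Comparison: the chosen plan sets against the shorter cage assembly an arene construction that never touches C4/C4' and bond formations of known type; both roads share the endgame from 21.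

Key step: step 7

Assumption: the stereodescriptors of the target SMILES are taken as those of natural epoxytwinol A; 1, 7, 11 and all reagents named are commercially available.

## Route

Step 1
Reactants: 1 methyl (R)-3-hydroxybutanoate (two molecules)
Product: 3 dimethyl (2R,3R)-2,3-bis[(1R)-1-hydroxyethyl]butanedioate, via dilithium alkoxide enolate 2 (not isolated)
Conditions: LiN(i-Pr)2 (2.2 equiv), THF, −78 → −30 °C; CuCl2 (1.1 equiv), DMF, −78 °C; aq NH4Cl
Reagents that add atoms: none
Why: Oxidative homocoupling of an ester enolate by a divalent copper halide, applied to the chelated Fráter–Seebach dianion. Each enolate carbon should bond on the face anti to the methyl group of the six-membered lithium chelate, as in Fráter–Seebach alkylation, which gives the C2-symmetric anti,anti (2R,3R) dimer and leaves the carbinol centres untouched.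

Step 2
Reactants: 3 dimethyl (2R,3R)-2,3-bis[(1R)-1-hydroxyethyl]butanedioate
Product: 4 dimethyl (2R,3R)-2,3-bis[(1R)-1-(tert-butyldimethylsilyloxy)ethyl]butanedioate
Conditions: TBSOTf, 2,6-lutidine, CH2Cl2, −78 → 0 °C
Reagents that add atoms: tert-butyldimethylsilyl trifluoromethanesulfonate, CC(C)(C)[Si](C)(C)OS(=O)(=O)C(F)(F)F
Why: Silylation of hindered secondary alcohols with a silyl triflate; prompt capping also forestalls lactonisation of each hydroxyl onto the distal ester.

Step 3
Reactants: 4 dimethyl (2R,3R)-2,3-bis[(1R)-1-(tert-butyldimethylsilyloxy)ethyl]butanedioate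
Product: 5 (2S,3S)-2,3-bis[(1R)-1-(tert-butyldimethylsilyloxy)ethyl]butane-1,4-diol
Conditions: i-Bu2AlH (6 equiv), CH2Cl2, −78 → 0 °C; aq KNaC4H4O6
Reagents that add atoms: none
Why: Exhaustive hydride reduction of both esters; aluminium alkoxides in CH2Cl2 should cause neither silyl migration nor epimerisation (the change of descriptor is a priority effect only).

Step 4
Reactants: 5 (2S,3S)-2,3-bis[(1R)-1-(tert-butyldimethylsilyloxy)ethyl]butane-1,4-diol
Product: 6 (2R,3R)-2,3-bis[(1R)-1-(tert-butyldimethylsilyloxy)ethyl]butanedial
Conditions: (COCl)2, DMSO, CH2Cl2, −78 °C; i-Pr2NEt, −78 → −30 °C; used at once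
Reagents that add atoms: none
Why: Swern oxidation; both hydroxyls are converted into alkoxysulfonium ions before base is added, so no lactol can form and be over-oxidised, and the hindered base at low temperature should spare the α-centres.

Step 5
Reactants: 6 (2R,3R)-2,3-bis[(1R)-1-(tert-butyldimethylsilyloxy)ethyl]butanedial; 7 dimethyl (1-diazo-2-oxopropyl)phosphonate
Product: 8 (3S,4S)-3,4-bis[(1R)-1-(tert-butyldimethylsilyloxy)ethyl]hexa-1,5-diyne
Conditions: K2CO3, MeOH, 0 → 23 °C
Reagents that add atoms: none
Why: Ohira–Bestmann form of the Seyferth–Gilbert homologation: methanolysis of 7 gives the diazomethylphosphonate anion, which turns each aldehyde into a terminal alkyne through an alkylidene carbene. The carbonate conditions are known to spare α-branched β-silyloxy aldehydes, and double homologation of 1,4-dialdehydes is established.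

Step 6
Reactants: 8 (3S,4S)-3,4-bis[(1R)-1-(tert-butyldimethylsilyloxy)ethyl]hexa-1,5-diyne
Product: 10 (4S,5S)-4,5-bis[(1R)-1-(tert-butyldimethylsilyloxy)ethyl]octa-2,6-diynedial, via dilithium bis-acetylide 9 (not isolated)
Conditions: n-BuLi (2.2 equiv), THF, −78 °C; DMF, −78 → 0 °C; poured into aq KH2PO4 at 0 °C
Reagents that add atoms: N,N-dimethylformamide, CN(C)C=O
Why: Formylation of lithium acetylides with DMF; the inverse quench into phosphate buffer releases the ynal without conjugate addition of dimethylamine.

Step 7
Reactants: 10 (4S,5S)-4,5-bis[(1R)-1-(tert-butyldimethylsilyloxy)ethyl]octa-2,6-diynedial; 11 2-methoxyfuran (6 equiv)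
Product: 13 2,2'-[(2R,3S,4S,5R)-2,5-bis(tert-butyldimethylsilyloxy)hexane-3,4-diyl]bis(3-hydroxy-6-methoxybenzaldehyde), via bis(methoxy-oxanorbornadiene) adduct 12 (not isolated)
Conditions: toluene, 23 → 45 °C, dark, no Lewis acid; silica gel on work-up to complete ring opening
Reagents that add atoms: none
Why: Each ynal undergoes a concerted but asynchronous intermolecular [4+2] cycloaddition with the furan; the closest known reaction type is the Diels–Alder addition of 2-alkoxyfurans to acetylenic carbonyl compounds with spontaneous opening to 4-alkoxyphenols. The unsubstituted, most nucleophilic furan carbon bonds to the ynal β-carbon (future C4a) and the methoxy-bearing carbon then closes the six-membered ring on the α-carbon (future C8a), so each carbocycle is closed by the second σ-bond of an intermolecular cycloaddition, four C–C bonds in all. In adduct 12 the bridgehead methoxy group pushes open the oxygen bridge and loss of the other bridgehead proton aromatises the ring, placing OH at C5 next to the side chain and OMe at C8 next to the aldehyde. The only stereocentres created are the bridgeheads of 12, which vanish on aromatisation; the four existing centres carry no hydrogen that is acidic under neutral thermal conditions. Regioselectivity should follow from the polarity match of the donor furan terminus with the acceptor β-carbon, reinforced sterically because the unsubstituted furan terminus meets the hindered alkyne carbon. Chemoselectivity for C≡C over C=O should follow from thermal conditions without Lewis acid, which disfavour vinylogous aldol addition and hetero-Diels–Alder reaction at the aldehyde. Excess 11 should carry both ynals through.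

Step 8
Reactants: 13 2,2'-[(2R,3S,4S,5R)-2,5-bis(tert-butyldimethylsilyloxy)hexane-3,4-diyl]bis(3-hydroxy-6-methoxybenzaldehyde)
Product: 14 2,2'-[(2R,3S,4S,5R)-2,5-bis(tert-butyldimethylsilyloxy)hexane-3,4-diyl]bis(3,6-dimethoxybenzaldehyde)
Conditions: MeI, Cs2CO3, DMF, 23 → 40 °C
Reagents that add atoms: iodomethane, CI
Why: Williamson O-methylation of the phenols; the caesium phenoxide is used because the hydroxyl sits next to the branched side chain.

Step 9
Reactants: 14 2,2'-[(2R,3S,4S,5R)-2,5-bis(tert-butyldimethylsilyloxy)hexane-3,4-diyl]bis(3,6-dimethoxybenzaldehyde)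
Product: 15 2,2'-[(2R,3S,4S,5R)-2,5-bis(tert-butyldimethylsilyloxy)hexane-3,4-diyl]bis(6-hydroxy-3-methoxybenzaldehyde)
Conditions: BCl3 (2.5 equiv), CH2Cl2, −78 → −40 °C; H2O
Reagents that add atoms: none
Why: Chelation-controlled demethylation: boron bound to the aldehyde oxygen and the ortho methoxy oxygen activates only that methyl group for chloride attack. The remote methyl ether stays, and the hindered secondary silyl ethers should survive the short exposure at low temperature.

Step 10
Reactants: 15 2,2'-[(2R,3S,4S,5R)-2,5-bis(tert-butyldimethylsilyloxy)hexane-3,4-diyl]bis(6-hydroxy-3-methoxybenzaldehyde)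
Product: 16 2,2'-[(2R,3S,4S,5R)-2,5-bis(tert-butyldimethylsilyloxy)hexane-3,4-diyl]bis[3-methoxy-6-(triisopropylsilyloxy)benzaldehyde]
Conditions: TIPSOTf, 2,6-lutidine, CH2Cl2, 0 °C
Reagents that add atoms: triisopropylsilyl trifluoromethanesulfonate, CC(C)[Si](C(C)C)(C(C)C)OS(=O)(=O)C(F)(F)F
Why: Silylation of the hydrogen-bonded phenol with a silyl triflate; the aryl triisopropylsilyl ether is chosen because it outlasts the acidic fluoride used later on the alkyl silyl ethers.

Step 11
Reactants: 16 2,2'-[(2R,3S,4S,5R)-2,5-bis(tert-butyldimethylsilyloxy)hexane-3,4-diyl]bis[3-methoxy-6-(triisopropylsilyloxy)benzaldehyde]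
Product: 17 (5S,6S,11Z)-5,6-bis[(1R)-1-(tert-butyldimethylsilyloxy)ethyl]-4,7-dimethoxy-1,10-bis(triisopropylsilyloxy)-5,6-dihydrodibenzo[a,e]cyclooctene
Conditions: TiCl4, Zn, pyridine, THF, reflux, slow addition of 16 at high dilution
Reagents that add atoms: none
Why: Intramolecular McMurry coupling of an aromatic dialdehyde by low-valent titanium, which forms the C1=C1' bond as the cis alkene of an eight-membered ring. The anti arrangement of the two bulky side chains about C4–C4' holds the aryl groups gauche and so favours cyclisation, and pyridine buffering protects the silyl ethers.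

Step 12
Reactants: 17 (5S,6S,11Z)-5,6-bis[(1R)-1-(tert-butyldimethylsilyloxy)ethyl]-4,7-dimethoxy-1,10-bis(triisopropylsilyloxy)-5,6-dihydrodibenzo[a,e]cyclooctene
Product: 18 (5S,6S,11Z)-5,6-bis[(1R)-1-hydroxyethyl]-4,7-dimethoxy-1,10-bis(triisopropylsilyloxy)-5,6-dihydrodibenzo[a,e]cyclooctene
Conditions: HF·pyridine, pyridine, THF, 0 → 23 °C
Reagents that add atoms: none
Why: Acidic fluoride cleaves the secondary alkyl silyl ethers while aryl triisopropylsilyl ethers are stable, and the buffered medium is too weakly acidic to protonate the alkene.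

Step 13
Reactants: 18 (5S,6S,11Z)-5,6-bis[(1R)-1-hydroxyethyl]-4,7-dimethoxy-1,10-bis(triisopropylsilyloxy)-5,6-dihydrodibenzo[a,e]cyclooctene
Product: 20 twin isochromane cage (1S,3R,4S,1'S,3'R,4'S)-5,5'-dimethoxy-3,3'-dimethyl-8,8'-bis(triisopropylsilyloxy)-1,1':4,4'-linked bis(isochromane), via bromo ether 19 (not isolated)
Conditions: N-bromosuccinimide (1.05 equiv), CH2Cl2, −78 °C; AgOTf (1.2 equiv), 2,6-di-tert-butyl-4-methylpyridine, −78 → 0 °C
Reagents that add atoms: none
Why: Bromoetherification followed by silver-assisted benzylic etherification. The two alkene faces are equivalent by the C2 axis, and the bromonium ion on either face is opened 6-exo at C1 by the carbinol oxygen on the opposite face (19). The benzylic bromide at C1', stabilised by the ortho silyloxy group, then ionises and is captured by the second carbinol oxygen on its own face, the only closure the ring allows, so C1 and C1' are dictated by C4 and C4' (1S,1'S); a hydride shift from C1 would need a bridgehead oxocarbenium ion and should not compete.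

Step 14
Reactants: 20 twin isochromane cage bis(triisopropylsilyl ether)
Product: 21 twin isochromane cage (1S,3R,4S,1'S,3'R,4'S)-5,5'-dimethoxy-3,3'-dimethyl-1,1':4,4'-linked bis(isochromane)-8,8'-diol
Conditions: Bu4NF, AcOH, THF, 0 °C
Reagents that add atoms: none
Why: Buffered fluoride cleaves the aryl silyl ethers; the cage ethers are inert because their benzylic carbons are bridgeheads, and acetic acid keeps the electron-rich phenolate from air oxidation.

Step 15
Reactants: 21 twin isochromane cage 8,8'-diol
Product: 22 twin cage bis(quinone monoketal) (1S,3R,4S,1'S,3'R,4'S)-5,5,5',5'-tetramethoxy-3,3'-dimethyl-1,1':4,4'-linked bis(3,4-dihydro-1H-isochromen-8(5H)-one)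
Conditions: PhI(OAc)2 (2.2 equiv), MeOH, 0 °C
Reagents that add atoms: methanol, CO
Why: Oxidative dearomatisation of a 4-methoxyphenol by a hypervalent iodine reagent in methanol: ligand exchange at iodine, loss of iodobenzene and capture of the phenoxenium ion at the para carbon by methanol give the p-quinone monoketal, with C8 as ketone and C5 as dimethyl ketal.

Step 16
Reactants: 22 twin cage bis(quinone monoketal)
Product: 23 twin cage bis(epoxy ketone) bis-ketal (1S,3R,4S,6R,7S in each half) 6,7:6',7'-diepoxy derivative of 22
Conditions: t-BuOOH, DBU, CH2Cl2, 0 → 23 °C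
Reagents that add atoms: tert-butyl hydroperoxide, CC(C)(C)OO
Why: Weitz–Scheffer epoxidation: the peroxide anion adds to C6, the β-carbon of the less substituted enone, and the enolate closes the oxirane, while the tetrasubstituted C4a=C8a enone is too hindered. The peroxide should approach each ring A from its convex face, the face of O2, because the opposite face is overhung by the O2'–C3' bridge of the other half; the bridgehead hydrogens at C1 and C4 cannot enolise, so the amidine base is tolerated.

Step 17
Reactants: 23 twin cage bis(epoxy ketone) bis-ketal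
Product: 24 twin cage bis(epoxy alcohol) bis-ketal (1S,3R,4S,6R,7R,8S in each half) 8,8'-diol from reduction of both ketones of 23
Conditions: i-Bu2AlH, THF, −78 °C; aq KNaC4H4O6
Reagents that add atoms: none
Why: 1,2-Reduction of an α,β-epoxy ketone by an aluminium hydride: aluminium bound to the oxirane oxygen delivers hydride on the oxirane face, which is also the open convex face, so each C8 hydroxyl should come out anti to its oxirane (8S; the change at C7 from S to R is a priority effect only).

Step 18
Reactants: 24 twin cage bis(epoxy alcohol) bis-ketal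
Product: 25 epoxytwinol A (1S,3R,4S,6R,7R,8S in each half)
Conditions: 48% aq HF, MeCN, 0 °C
Reagents that add atoms: water, O
Why: Acid hydrolysis of the dimethyl ketals through allylic oxocarbenium ions restores the two C5 enone carbonyls; the oxiranes are deactivated by the flanking carbonyl being formed, and the cage ethers cannot ionise at bridgeheads.

## Compound list

1 | methyl (R)-3-hydroxybutanoate | C[C@@H](O)CC(=O)OC | starting material
2 | dilithium alkoxide enolate of 1 (chelated dianion) | C[C@@H]([O-])/C=C(\[O-])OC.[Li+].[Li+] | intermediate (not isolated)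
3 | dimethyl (2R,3R)-2,3-bis[(1R)-1-hydroxyethyl]butanedioate | C[C@@H](O)[C@H](C(=O)OC)[C@@H](C(=O)OC)[C@@H](C)O | intermediate
4 | dimethyl (2R,3R)-2,3-bis[(1R)-1-(tert-butyldimethylsilyloxy)ethyl]butanedioate | C[C@@H](O[Si](C)(C)C(C)(C)C)[C@H](C(=O)OC)[C@@H](C(=O)OC)[C@@H](C)O[Si](C)(C)C(C)(C)C | intermediate
5 | (2S,3S)-2,3-bis[(1R)-1-(tert-butyldimethylsilyloxy)ethyl]butane-1,4-diol | C[C@@H](O[Si](C)(C)C(C)(C)C)[C@H](CO)[C@@H](CO)[C@@H](C)O[Si](C)(C)C(C)(C)C | intermediate
6 | (2R,3R)-2,3-bis[(1R)-1-(tert-butyldimethylsilyloxy)ethyl]butanedial | C[C@@H](O[Si](C)(C)C(C)(C)C)[C@H](C=O)[C@@H](C=O)[C@@H](C)O[Si](C)(C)C(C)(C)C | intermediate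
7 | dimethyl (1-diazo-2-oxopropyl)phosphonate | CC(=O)C(=[N+]=[N-])P(=O)(OC)OC | starting material
8 | (3S,4S)-3,4-bis[(1R)-1-(tert-butyldimethylsilyloxy)ethyl]hexa-1,5-diyne | C[C@@H](O[Si](C)(C)C(C)(C)C)[C@H](C#C)[C@@H](C#C)[C@@H](C)O[Si](C)(C)C(C)(C)C | intermediate
9 | dilithium bis-acetylide of 8 | C[C@@H](O[Si](C)(C)C(C)(C)C)[C@H](C#[C-])[C@@H](C#[C-])[C@@H](C)O[Si](C)(C)C(C)(C)C.[Li+].[Li+] | intermediate (not isolated)
10 | (4S,5S)-4,5-bis[(1R)-1-(tert-butyldimethylsilyloxy)ethyl]octa-2,6-diynedial | C[C@@H](O[Si](C)(C)C(C)(C)C)[C@H](C#CC=O)[C@@H](C#CC=O)[C@@H](C)O[Si](C)(C)C(C)(C)C | intermediate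
11 | 2-methoxyfuran | COc1ccco1 | starting material
12 | (2R,3S,4S,5R)-2,5-bis(tert-butyldimethylsilyloxy)-3,4-bis(2-formyl-1-methoxy-7-oxabicyclo[2.2.1]hepta-2,5-dien-3-yl)hexane (bridgehead configuration undefined) | C[C@@H](O[Si](C)(C)C(C)(C)C)[C@H](C1=C(C=O)C2(OC)C=CC1O2)[C@@H](C1=C(C=O)C2(OC)C=CC1O2)[C@@H](C)O[Si](C)(C)C(C)(C)C | intermediate (not isolated)
13 | 2,2'-[(2R,3S,4S,5R)-2,5-bis(tert-butyldimethylsilyloxy)hexane-3,4-diyl]bis(3-hydroxy-6-methoxybenzaldehyde) | C[C@@H](O[Si](C)(C)C(C)(C)C)[C@H](c1c(O)ccc(OC)c1C=O)[C@@H](c1c(O)ccc(OC)c1C=O)[C@@H](C)O[Si](C)(C)C(C)(C)C | intermediate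
14 | 2,2'-[(2R,3S,4S,5R)-2,5-bis(tert-butyldimethylsilyloxy)hexane-3,4-diyl]bis(3,6-dimethoxybenzaldehyde) | C[C@@H](O[Si](C)(C)C(C)(C)C)[C@H](c1c(OC)ccc(OC)c1C=O)[C@@H](c1c(OC)ccc(OC)c1C=O)[C@@H](C)O[Si](C)(C)C(C)(C)C | intermediate
15 | 2,2'-[(2R,3S,4S,5R)-2,5-bis(tert-butyldimethylsilyloxy)hexane-3,4-diyl]bis(6-hydroxy-3-methoxybenzaldehyde) | C[C@@H](O[Si](C)(C)C(C)(C)C)[C@H](c1c(OC)ccc(O)c1C=O)[C@@H](c1c(OC)ccc(O)c1C=O)[C@@H](C)O[Si](C)(C)C(C)(C)C | intermediate
16 | 2,2'-[(2R,3S,4S,5R)-2,5-bis(tert-butyldimethylsilyloxy)hexane-3,4-diyl]bis[3-methoxy-6-(triisopropylsilyloxy)benzaldehyde] | C[C@@H](O[Si](C)(C)C(C)(C)C)[C@H](c1c(OC)ccc(O[Si](C(C)C)(C(C)C)C(C)C)c1C=O)[C@@H](c1c(OC)ccc(O[Si](C(C)C)(C(C)C)C(C)C)c1C=O)[C@@H](C)O[Si](C)(C)C(C)(C)C | intermediate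
17 | (5S,6S,11Z)-5,6-bis[(1R)-1-(tert-butyldimethylsilyloxy)ethyl]-4,7-dimethoxy-1,10-bis(triisopropylsilyloxy)-5,6-dihydrodibenzo[a,e]cyclooctene | C[C@@H](O[Si](C)(C)C(C)(C)C)[C@@H]1c2c(OC)ccc(O[Si](C(C)C)(C(C)C)C(C)C)c2/C=C\c2c(O[Si](C(C)C)(C(C)C)C(C)C)ccc(OC)c2[C@H]1[C@@H](C)O[Si](C)(C)C(C)(C)C | intermediate
18 | (5S,6S,11Z)-5,6-bis[(1R)-1-hydroxyethyl]-4,7-dimethoxy-1,10-bis(triisopropylsilyloxy)-5,6-dihydrodibenzo[a,e]cyclooctene | C[C@@H](O)[C@@H]1c2c(OC)ccc(O[Si](C(C)C)(C(C)C)C(C)C)c2/C=C\c2c(O[Si](C(C)C)(C(C)C)C(C)C)ccc(OC)c2[C@H]1[C@@H](C)O | intermediate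
19 | bromo ether: 20 lacking the O2'–C1' bond, with bromine on C1' (trans to O2 across C1–C1') and free hydroxyl on C3' | C[C@H]1O[C@H]2c3c(c(OC)ccc3O[Si](C(C)C)(C(C)C)C(C)C)[C@@H]1[C@H]([C@@H](C)O)c1c(OC)ccc(O[Si](C(C)C)(C(C)C)C(C)C)c1[C@@H]2Br | intermediate (not isolated)
20 | twin isochromane cage (1S,3R,4S,1'S,3'R,4'S)-5,5'-dimethoxy-3,3'-dimethyl-8,8'-bis(triisopropylsilyloxy)-1,1':4,4'-linked bis(isochromane) | C[C@H]1O[C@H]2c3c(c(OC)ccc3O[Si](C(C)C)(C(C)C)C(C)C)[C@@H]1[C@H]1c3c(c(O[Si](C(C)C)(C(C)C)C(C)C)ccc3OC)[C@@H]2O[C@@H]1C | intermediate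
21 | twin isochromane cage (1S,3R,4S,1'S,3'R,4'S)-5,5'-dimethoxy-3,3'-dimethyl-1,1':4,4'-linked bis(isochromane)-8,8'-diol | C[C@H]1O[C@H]2c3c(c(OC)ccc3O)[C@@H]1[C@H]1c3c(c(O)ccc3OC)[C@@H]2O[C@@H]1C | intermediate
22 | twin cage bis(quinone monoketal), (1S,3R,4S,1'S,3'R,4'S)-5,5,5',5'-tetramethoxy-3,3'-dimethyl-1,1':4,4'-linked bis(3,4-dihydro-1H-isochromen-8(5H)-one) | C[C@H]1O[C@H]2C3=C(C(OC)(OC)C=CC3=O)[C@@H]1[C@H]1C3=C(C(=O)C=CC3(OC)OC)[C@@H]2O[C@@H]1C | intermediate
23 | twin cage bis(epoxy ketone) bis-ketal, 6,7:6',7'-diepoxide of 22 (1S,3R,4S,6R,7S in each half) | C[C@H]1O[C@H]2C3=C(C(OC)(OC)[C@@H]4O[C@@H]4C3=O)[C@@H]1[C@H]1C3=C(C(=O)[C@H]4O[C@H]4C3(OC)OC)[C@@H]2O[C@@H]1C | intermediate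
24 | twin cage bis(epoxy alcohol) bis-ketal, 8,8'-diol of 23 (1S,3R,4S,6R,7R,8S in each half) | C[C@H]1O[C@H]2C3=C(C(OC)(OC)[C@@H]4O[C@@H]4[C@H]3O)[C@@H]1[C@H]1C3=C([C@H](O)[C@H]4O[C@H]4C3(OC)OC)[C@@H]2O[C@@H]1C | intermediate
25 | epoxytwinol A (1S,3R,4S,6R,7R,8S in each half) | C[C@H]1O[C@H]2C3=C(C(=O)[C@@H]4O[C@@H]4[C@H]3O)[C@@H]1[C@H]1C3=C([C@H](O)[C@H]4O[C@H]4C3=O)[C@@H]2O[C@@H]1C | target

## Step count and least certain steps

Total step count: 18. Longest linear sequence: 18 steps, from 1 to 25; 7 and 11 are bought.

**Step 7 (key step).** The cycloaddition may be slow at the β-carbon, which sits next to a branched, silyloxy-substituted centre. Addition of the electron-rich furan to the free aldehyde, and acid-triggered decomposition of the furan by the phenol being formed, could then take over. Fallback: move the acceptor to the ester oxidation level, where only the alkyne can react. From 8, n-BuLi then methyl chloroformate should give dimethyl (4S,5S)-4,5-bis[(1R)-1-(tert-butyldimethylsilyloxy)ethyl]octa-2,6-diynedioate F1. Cycloaddition with 11 (toluene, 80–100 °C) should give the bis(3-hydroxy-6-methoxybenzoate) F2. O-Methylation (MeI, Cs2CO3) gives the bis(3,6-dimethoxybenzoate) F3, reduction with i-Bu2AlH the bis(benzylic alcohol) F4, and oxidation with MnO2 returns to the route at 14.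

**Step 1.** Halogen transfer from the copper halide to the enolate, followed by displacement of the halide by the neighbouring alkoxide (glycidate formation), may compete with coupling. Facial control in the coupling of two chelated enolates may also be incomplete, so that a diastereomer mixture forms; only the anti,anti isomer can later close the cage. Fallback: lock the oxygen in an acetal. Saponification of 1 (LiOH) gives (R)-3-hydroxybutanoic acid F5. Acetalisation with pivalaldehyde (TsOH cat.) gives (2R,6R)-2-tert-butyl-6-methyl-1,3-dioxan-4-one F6, whose lithium enolate is known to react trans to the ring substituents and cannot form an oxirane. Oxidative coupling (LiN(i-Pr)2; CuCl2) should give the 5,5'-linked bis(dioxanone) F7, and methanolysis (HCl, MeOH) returns to the route at 3.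

**Step 11.** The coupling may stall at the titanium pinacolate, because deoxygenation needs forcing conditions. Intermolecular coupling of the hindered 2,6-disubstituted benzaldehydes and loss of silyl groups to the Lewis-acidic medium are further risks. Fallback: separate C–C formation from deoxygenation and close the ethers by ionisation. From 16, SmI2 (THF, −78 → 0 °C) should give the ring C 1,2-diol F8 (pinacol coupling). HF·pyridine gives the tetraol F9. BF3·OEt2 (or camphorsulfonic acid) in CH2Cl2 should effect double dehydrative benzylic etherification and return to the route at 20. The weakness of this fallback is a hydride shift at the first benzylic cation.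

**Step 13.** Electrophilic bromination of the two electron-rich arenes may compete with attack on the hindered alkene, and the benzylic bromide may be lost before silver is added. Fallback: deliver oxygen, not halogen, to the alkene. From 18, dimethyldioxirane (acetone, −20 °C) should give the cis-11,12-epoxide F10 (one isomer, since the alkene faces are equivalent). Camphorsulfonic acid in CH2Cl2 should then open the oxirane 6-exo at C1 with one carbinol and replace the resulting benzylic hydroxyl at C1' with the other, returning to the route at 20.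

**Step 16.** Facial selectivity may be poor: the two faces of the C6=C7 bond differ only through the overhang of the other half, which is several bonds away, so diastereomeric epoxides may form. Fallback: change from substrate control to reagent control. Trityl hydroperoxide, NaN(SiMe3)2 and the appropriate enantiomer of diisopropyl tartrate are used, the known tartrate-mediated nucleophilic epoxidation of quinone monoketals. It sets out from 22 and returns at 23 and makes no compound outside the list (F0).

## Further compounds

F1 | step 7 | dimethyl (4S,5S)-4,5-bis[(1R)-1-(tert-butyldimethylsilyloxy)ethyl]octa-2,6-diynedioate | C[C@@H](O[Si](C)(C)C(C)(C)C)[C@H](C#CC(=O)OC)[C@@H](C#CC(=O)OC)[C@@H](C)O[Si](C)(C)C(C)(C)C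
F2 | step 7 | dimethyl 2,2'-[(2R,3S,4S,5R)-2,5-bis(tert-butyldimethylsilyloxy)hexane-3,4-diyl]bis(3-hydroxy-6-methoxybenzoate) | C[C@@H](O[Si](C)(C)C(C)(C)C)[C@H](c1c(O)ccc(OC)c1C(=O)OC)[C@@H](c1c(O)ccc(OC)c1C(=O)OC)[C@@H](C)O[Si](C)(C)C(C)(C)C
F3 | step 7 | dimethyl 2,2'-[(2R,3S,4S,5R)-2,5-bis(tert-butyldimethylsilyloxy)hexane-3,4-diyl]bis(3,6-dimethoxybenzoate) | C[C@@H](O[Si](C)(C)C(C)(C)C)[C@H](c1c(OC)ccc(OC)c1C(=O)OC)[C@@H](c1c(OC)ccc(OC)c1C(=O)OC)[C@@H](C)O[Si](C)(C)C(C)(C)C
F4 | step 7 | {[(2R,3S,4S,5R)-2,5-bis(tert-butyldimethylsilyloxy)hexane-3,4-diyl]bis(3,6-dimethoxy-2,1-phenylene)}dimethanol | C[C@@H](O[Si](C)(C)C(C)(C)C)[C@H](c1c(OC)ccc(OC)c1CO)[C@@H](c1c(OC)ccc(OC)c1CO)[C@@H](C)O[Si](C)(C)C(C)(C)C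
F5 | step 1 | (R)-3-hydroxybutanoic acid | C[C@@H](O)CC(=O)O
F6 | step 1 | (2R,6R)-2-tert-butyl-6-methyl-1,3-dioxan-4-one | C[C@@H]1CC(=O)O[C@H](C(C)(C)C)O1
F7 | step 1 | (2R,2'R,5R,5'R,6R,6'R)-2,2'-di-tert-butyl-6,6'-dimethyl-[5,5'-bi(1,3-dioxane)]-4,4'-dione | C[C@@H]1[C@@H]([C@H]2C(=O)O[C@H](C(C)(C)C)O[C@@H]2C)C(=O)O[C@H](C(C)(C)C)O1
F8 | step 11 | (5S,6S)-5,6-bis[(1R)-1-(tert-butyldimethylsilyloxy)ethyl]-4,7-dimethoxy-1,10-bis(triisopropylsilyloxy)-5,6,11,12-tetrahydrodibenzo[a,e]cyclooctene-11,12-diol (carbinol configuration undefined) | C[C@@H](O[Si](C)(C)C(C)(C)C)[C@@H]1c2c(OC)ccc(O[Si](C(C)C)(C(C)C)C(C)C)c2C(O)C(O)c2c(O[Si](C(C)C)(C(C)C)C(C)C)ccc(OC)c2[C@H]1[C@@H](C)O[Si](C)(C)C(C)(C)C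
F9 | step 11 | (5S,6S)-5,6-bis[(1R)-1-hydroxyethyl]-4,7-dimethoxy-1,10-bis(triisopropylsilyloxy)-5,6,11,12-tetrahydrodibenzo[a,e]cyclooctene-11,12-diol (carbinol configuration undefined) | C[C@@H](O)[C@@H]1c2c(OC)ccc(O[Si](C(C)C)(C(C)C)C(C)C)c2C(O)C(O)c2c(O[Si](C(C)C)(C(C)C)C(C)C)ccc(OC)c2[C@H]1[C@@H](C)O
F10 | step 13 | cis-11,12-epoxide of 18 | C[C@@H](O)[C@@H]1c2c(OC)ccc(O[Si](C(C)C)(C(C)C)C(C)C)c2[C@@H]2O[C@@H]2c2c(O[Si](C(C)C)(C(C)C)C(C)C)ccc(OC)c2[C@H]1[C@@H](C)O
F0 | step 16 | none | none
A1 | alternative 1 | tetraboryl aromatic cage | C[C@H]1O[C@H]2c3c(c(B4OC(C)(C)C(C)(C)O4)ccc3B4OC(C)(C)C(C)(C)O4)[C@@H]1[C@H]1c3c(c(B4OC(C)(C)C(C)(C)O4)ccc3B4OC(C)(C)C(C)(C)O4)[C@@H]2O[C@@H]1C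
A2 | alternative 1 | 5,8-dimethyl-2,3,6,7-tetrakis[(4,4,5,5-tetramethyl-1,3,2-dioxaborolan-2-yl)ethynyl]-1,4-dioxocane, configured as the corresponding centres of 25 | C[C@H]1O[C@@H](C#CB2OC(C)(C)C(C)(C)O2)[C@H](C#CB2OC(C)(C)C(C)(C)O2)O[C@H](C)[C@H](C#CB2OC(C)(C)C(C)(C)O2)[C@H]1C#CB2OC(C)(C)C(C)(C)O2
A3 | alternative 1 | acetylene | C#C
A4 | alternative 2 | bis(epoxy ketone) bis-ketal (identical with 23) | C[C@H]1O[C@H]2C3=C(C(OC)(OC)[C@@H]4O[C@@H]4C3=O)[C@@H]1[C@H]1C3=C(C(=O)[C@H]4O[C@H]4C3(OC)OC)[C@@H]2O[C@@H]1C
A5 | alternative 3 | C2-symmetric bis(4-methoxyphenol) cage (identical with 21) | C[C@H]1O[C@H]2c3c(c(OC)ccc3O)[C@@H]1[C@H]1c3c(c(O)ccc3OC)[C@@H]2O[C@@H]1C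
A6 | alternative 3 | (2R,3S,4S,5R)-3,4-bis(5-hydroxy-2-methoxyphenyl)hexane-2,5-diol | C[C@@H](O)[C@H](c1cc(O)ccc1OC)[C@@H](c1cc(O)ccc1OC)[C@@H](C)O
A7 | alternative 3 | glyoxal | O=CC=O
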